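The route rests on cutting each nonanoyl arm between the carbons alpha and beta to its ketone. One iridium-catalysed hydrogen-borrowing reaction joins two molecules of 2,6-dimethoxyacetophenone to both primary alcohols of a tetramethoxybiaryl bis(7-hydroxyheptyl) diol, making both C–C bonds at the ketone oxidation level with water as the only by-product. The feature exploited is the C(=O)–CH2 unit on C1 of each terminal ring (rings C and D), whose C2 and C6 both bear oxygen: this flanked, twisted carbonyl is alkylated once at its methyl group and is not reduced. The diol comes from a Suzuki-derived biaryl dialdehyde (rings A and B) by double Wittig olefination and hydrogenation; global demethylation ends the synthesis.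

Key step: step 5

Structure check: each arm has eight CH2 groups between ring and carbonyl, seven from a heptanol arm of 8 and one from the methyl group of 9. The biaryl bond lies ortho to an oxygen on ring A and ortho to the alkyl arm on ring B. No structure needed correction, but the biaryl union needs one boron partner, which 4 supplies.

Assumption: 3 and 4 are bought as such. The alkene geometry of 7 (drawn Z,Z, the isomer a salt-free Wittig reaction should favour) is immaterial because step 4 saturates both double bonds.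

Step 1
Reactants: 1 6-bromohexan-1-ol
Product: 2 (6-hydroxyhexyl)triphenylphosphonium bromide
Conditions: PPh3 (1.05 equiv), MeCN, reflux
Reagents that add atoms: triphenylphosphine, c1ccc(cc1)P(c1ccccc1)c1ccccc1
Why: Phosphonium salt formation by SN2 attack of the phosphine on the primary bromide should be clean, since the free hydroxyl does not compete and the salt crystallises.

Step 2
Reactants: 3 3-bromo-4,5-dimethoxybenzaldehyde (5-bromoveratraldehyde); 4 (2-formyl-4,5-dimethoxyphenyl)boronic acid
Product: 5 4,5,5',6'-tetramethoxybiphenyl-2,3'-dicarbaldehyde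
Conditions: Pd(OAc)2 (3 mol%), SPhos (6 mol%), K3PO4 (3 equiv), 4 (1.3 equiv), toluene/H2O, 80 °C
Reagents that add atoms: none
Why: Suzuki–Miyaura cross-coupling with the SPhos-ligated zerovalent palladium catalyst formed in the flask should join the two rings faster than the ortho-formyl boronic acid loses boron, and both aldehydes are spectators.

Step 3
Reactants: 5 4,5,5',6'-tetramethoxybiphenyl-2,3'-dicarbaldehyde; 2 (6-hydroxyhexyl)triphenylphosphonium bromide
Product: 7 (Z,Z)-7,7'-(4,5,5',6'-tetramethoxybiphenyl-2,3'-diyl)bis(hept-6-en-1-ol), via sodium alkoxide ylide 6 (not isolated)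
Conditions: 2 (3 equiv), NaN(SiMe3)2 (6 equiv), THF, 0 °C; then 5, −78 °C → rt; H2O
Reagents that add atoms: none
Why: Double Wittig olefination with a non-stabilised ylide should convert both non-enolisable aryl aldehydes, because the second equivalent of base per salt masks the hydroxyl as its alkoxide so that the ylide is not quenched.

Step 4
Reactants: 7 (Z,Z)-7,7'-(4,5,5',6'-tetramethoxybiphenyl-2,3'-diyl)bis(hept-6-en-1-ol)
Product: 8 7,7'-(4,5,5',6'-tetramethoxybiphenyl-2,3'-diyl)bis(heptan-1-ol)
Conditions: H2 (1 atm), 10% Pd/C (palladium on carbon), EtOAc, rt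
Reagents that add atoms: none
Why: Heterogeneous catalytic hydrogenation should saturate both styrene-type double bonds whatever their geometry and leave the arenes, the aryl methyl ethers and the primary alcohols untouched.

Step 5
Reactants: 8 7,7'-(4,5,5',6'-tetramethoxybiphenyl-2,3'-diyl)bis(heptan-1-ol); 9 2,6-dimethoxyacetophenone
Product: 12 9,9'-(4,5,5',6'-tetramethoxybiphenyl-2,3'-diyl)bis[1-(2,6-dimethoxyphenyl)nonan-1-one], via biaryl diheptanal 10 (not isolated), via bis-enone 11 (not isolated)
Conditions: [Cp*IrCl2]2 (4 mol%), KOH (4 equiv), 9 (4 equiv), toluene, 85 °C, sealed tube under Ar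
Reagents that add atoms: none
Why: The base-activated Cp*Ir catalyst (trivalent iridium) dehydrogenates each primary alcohol of 8 to an aldehyde (10 shows both arms at that stage) and holds the hydrogen as an iridium hydride. The potassium enolate of 9 then condenses with each aldehyde by crossed aldol addition and dehydration to the E-enone (11), and the iridium hydride returns the hydrogen to the enone C=C, which leaves the saturated ketone and water. The closest known reaction type is the iridium-catalysed hydrogen-borrowing alpha-alkylation of di-ortho-substituted aryl methyl ketones with primary alcohols, applied here twice on one diol. No ring is closed and no stereocentre is created. The selectivities needed are single alkylation at the CH3 group, reduction of C=C in preference to C=O and crossed instead of self-aldol reaction of the ketone; all three follow from the methoxy groups at C2 and C6 of 9, which twist the carbonyl out of the ring plane and shield it from hydride and from its own enolate, while the more hindered alpha-CH2 of the product should not react again at this temperature. Excess 9 should intercept each aldehyde before it self-condenses, and the closed vessel keeps the borrowed hydrogen available for the return step.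

Step 6
Reactants: 12 9,9'-(4,5,5',6'-tetramethoxybiphenyl-2,3'-diyl)bis[1-(2,6-dimethoxyphenyl)nonan-1-one]
Product: 13 9,9'-(4,5,5',6'-tetrahydroxybiphenyl-2,3'-diyl)bis[1-(2,6-dihydroxyphenyl)nonan-1-one]
Conditions: BBr3 (16 equiv), CH2Cl2, −78 °C → rt; then H2O, 0 °C, under Ar
Reagents that add atoms: none
Why: Lewis-acid cleavage of aryl methyl ethers with BBr3 (boron binds each ether oxygen, bromide removes the methyl group by SN2, water hydrolyses the aryl borates) should free all eight phenols, while the ketones and the saturated chains are inert.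

Compound list
1 | 6-bromohexan-1-ol | OCCCCCCBr | starting material
2 | (6-hydroxyhexyl)triphenylphosphonium bromide | OCCCCCC[P+](c1ccccc1)(c1ccccc1)c1ccccc1.[Br-] | intermediate
3 | 3-bromo-4,5-dimethoxybenzaldehyde (5-bromoveratraldehyde) | COc1cc(C=O)cc(Br)c1OC | starting material
4 | (2-formyl-4,5-dimethoxyphenyl)boronic acid | COc1cc(C=O)c(B(O)O)cc1OC | starting material
5 | 4,5,5',6'-tetramethoxybiphenyl-2,3'-dicarbaldehyde | COc1cc(C=O)cc(-c2cc(OC)c(OC)cc2C=O)c1OC | intermediate
6 | sodium 6-(triphenylphosphoranylidene)hexan-1-olate (alkoxide ylide, formed in the flask) | [Na+].[O-]CCCCCC=P(c1ccccc1)(c1ccccc1)c1ccccc1 | intermediate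
7 | (Z,Z)-7,7'-(4,5,5',6'-tetramethoxybiphenyl-2,3'-diyl)bis(hept-6-en-1-ol) (any E isomers are carried on together) | OCCCCC/C=C\c1cc(OC)c(OC)c(-c2cc(OC)c(OC)cc2/C=C\CCCCCO)c1 | intermediate
8 | 7,7'-(4,5,5',6'-tetramethoxybiphenyl-2,3'-diyl)bis(heptan-1-ol) | OCCCCCCCc1cc(OC)c(OC)c(-c2cc(OC)c(OC)cc2CCCCCCCO)c1 | intermediate
9 | 2,6-dimethoxyacetophenone | CC(=O)c1c(OC)cccc1OC | starting material
10 | 7,7'-(4,5,5',6'-tetramethoxybiphenyl-2,3'-diyl)diheptanal | O=CCCCCCCc1cc(OC)c(OC)c(-c2cc(OC)c(OC)cc2CCCCCCC=O)c1 | intermediate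
11 | (E,E)-9,9'-(4,5,5',6'-tetramethoxybiphenyl-2,3'-diyl)bis[1-(2,6-dimethoxyphenyl)non-2-en-1-one] | COc1cccc(OC)c1C(=O)/C=C/CCCCCCc1cc(OC)c(OC)c(-c2cc(OC)c(OC)cc2CCCCCC/C=C/C(=O)c2c(OC)cccc2OC)c1 | intermediate
12 | 9,9'-(4,5,5',6'-tetramethoxybiphenyl-2,3'-diyl)bis[1-(2,6-dimethoxyphenyl)nonan-1-one] | COc1cccc(OC)c1C(=O)CCCCCCCCc1cc(OC)c(OC)c(-c2cc(OC)c(OC)cc2CCCCCCCCC(=O)c2c(OC)cccc2OC)c1 | intermediate
13 | 9,9'-(4,5,5',6'-tetrahydroxybiphenyl-2,3'-diyl)bis[1-(2,6-dihydroxyphenyl)nonan-1-one] | O=C(CCCCCCCCc1cc(O)c(O)c(-c2cc(O)c(O)cc2CCCCCCCCC(=O)c2c(O)cccc2O)c1)c1c(O)cccc1O | target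

Total step count: 6.
Longest linear sequence: 5 steps (steps 2, 3, 4, 5, 6 from 3 and 4; equally steps 1, 3, 4, 5, 6 from 1).

Steps most likely to fail

Step 5. One arm may stall at the alcohol or enone stage, the aldehyde may self-condense before the enolate of 9 captures it, or hydrogen may be lost so that enone remains. The fallback replaces the catalytic redox relay by stoichiometric steps; it sets out from 8 and returns at 12. Diol 8 is oxidised with Dess–Martin periodinane (CH2Cl2, NaHCO3) to dialdehyde 10, now isolated. Addition of 10 to the lithium enolate of 9 (LiN(i-Pr)2, THF, −78 °C) should give the bis(beta-hydroxy ketone) 9,9'-(4,5,5',6'-tetramethoxybiphenyl-2,3'-diyl)bis[1-(2,6-dimethoxyphenyl)-3-hydroxynonan-1-one] F1 as a mixture of diastereomers. Mesylation and E1cB elimination (MsCl, Et3N, CH2Cl2, 0 °C → rt) should give bis-enone 11, and hydrogenation of its two C=C bonds (H2, Pd/C, EtOAc) should give 12, the hindered aryl ketones being left alone.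

Step 6. Cleavage of eight ethers may stop short and give partly methylated mixtures, and the catechols may oxidise in air during work-up. The fallback exchanges methyl for methoxymethyl protection, so that the last step becomes a mild acetal cleavage; it sets out from phosphonium salt 2 and returns at 13.
- Purchased 3-bromo-4,5-dihydroxybenzaldehyde is protected (MOMCl, i-Pr2NEt, CH2Cl2) to 3-bromo-4,5-bis(methoxymethoxy)benzaldehyde F2.
- F2 is borylated (B2pin2, Pd(dppf)Cl2, KOAc, dioxane, 90 °C) to 3,4-bis(methoxymethoxy)-5-(4,4,5,5-tetramethyl-1,3,2-dioxaborolan-2-yl)benzaldehyde F3.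
- Purchased 2-bromo-4,5-dihydroxybenzaldehyde is protected in the same way to 2-bromo-4,5-bis(methoxymethoxy)benzaldehyde F4.
- Suzuki–Miyaura coupling of F3 and F4 under the conditions of step 2 should give 4,5,5',6'-tetrakis(methoxymethoxy)biphenyl-2,3'-dicarbaldehyde F5.
- Wittig olefination of F5 with ylide 6 (from 2, as in step 3) should give the diene diol (Z,Z)-7,7'-[4,5,5',6'-tetrakis(methoxymethoxy)biphenyl-2,3'-diyl]bis(hept-6-en-1-ol) F6.
- Hydrogenation (H2, Pd/C, EtOAc) should give 7,7'-[4,5,5',6'-tetrakis(methoxymethoxy)biphenyl-2,3'-diyl]bis(heptan-1-ol) F7.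
- Purchased 2,6-dihydroxyacetophenone is protected (NaH, MOMCl, DMF) to 2,6-bis(methoxymethoxy)acetophenone F8.
- Hydrogen-borrowing coupling of F7 with F8 under the conditions of step 5 (the acetals tolerate KOH) should give the octakis(methoxymethyl) ether of the target F9.
- HCl in MeOH at rt should then release 13.

Step 2. Protodeboronation of the ortho-formyl boronic acid may outpace transmetalation, and homocoupling may consume the partners. The fallback reverses the roles of the two rings; it sets out from 3 and returns at 5. Miyaura borylation of 3 (B2pin2, Pd(dppf)Cl2, KOAc, dioxane, 90 °C) should give 3,4-dimethoxy-5-(4,4,5,5-tetramethyl-1,3,2-dioxaborolan-2-yl)benzaldehyde F10, a boronate with no ortho carbonyl group. Suzuki–Miyaura coupling of F10 with purchased 2-bromo-4,5-dimethoxybenzaldehyde (Pd(OAc)2, SPhos, K3PO4, toluene/H2O, 80 °C), whose C–Br bond is activated by the ortho formyl group, should give 5.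

Further compounds
F1 | step 5 | 9,9'-(4,5,5',6'-tetramethoxybiphenyl-2,3'-diyl)bis[1-(2,6-dimethoxyphenyl)-3-hydroxynonan-1-one] (mixture of diastereomers) | COc1cccc(OC)c1C(=O)CC(O)CCCCCCc1cc(OC)c(OC)c(-c2cc(OC)c(OC)cc2CCCCCCC(O)CC(=O)c2c(OC)cccc2OC)c1
F2 | step 6 | 3-bromo-4,5-bis(methoxymethoxy)benzaldehyde | COCOc1cc(C=O)cc(Br)c1OCOC
F3 | step 6 | 3,4-bis(methoxymethoxy)-5-(4,4,5,5-tetramethyl-1,3,2-dioxaborolan-2-yl)benzaldehyde | COCOc1cc(C=O)cc(B2OC(C)(C)C(C)(C)O2)c1OCOC
F4 | step 6 | 2-bromo-4,5-bis(methoxymethoxy)benzaldehyde | COCOc1cc(Br)c(C=O)cc1OCOC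
F5 | step 6 | 4,5,5',6'-tetrakis(methoxymethoxy)biphenyl-2,3'-dicarbaldehyde | COCOc1cc(C=O)cc(-c2cc(OCOC)c(OCOC)cc2C=O)c1OCOC
F6 | step 6 | (Z,Z)-7,7'-[4,5,5',6'-tetrakis(methoxymethoxy)biphenyl-2,3'-diyl]bis(hept-6-en-1-ol) | OCCCCC/C=C\c1cc(OCOC)c(OCOC)c(-c2cc(OCOC)c(OCOC)cc2/C=C\CCCCCO)c1
F7 | step 6 | 7,7'-[4,5,5',6'-tetrakis(methoxymethoxy)biphenyl-2,3'-diyl]bis(heptan-1-ol) | OCCCCCCCc1cc(OCOC)c(OCOC)c(-c2cc(OCOC)c(OCOC)cc2CCCCCCCO)c1
F8 | step 6 | 2,6-bis(methoxymethoxy)acetophenone | CC(=O)c1c(OCOC)cccc1OCOC
F9 | step 6 | 9,9'-[4,5,5',6'-tetrakis(methoxymethoxy)biphenyl-2,3'-diyl]bis{1-[2,6-bis(methoxymethoxy)phenyl]nonan-1-one} | COCOc1cccc(OCOC)c1C(=O)CCCCCCCCc1cc(OCOC)c(OCOC)c(-c2cc(OCOC)c(OCOC)cc2CCCCCCCCC(=O)c2c(OCOC)cccc2OCOC)c1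
F10 | step 2 | 3,4-dimethoxy-5-(4,4,5,5-tetramethyl-1,3,2-dioxaborolan-2-yl)benzaldehyde | COc1cc(C=O)cc(B2OC(C)(C)C(C)(C)O2)c1OC
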